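L cannot keep falling in Wednesday's flask unless something still consumes it, yet J reads 0% at 15.0 h while L goes from 56% at 4.00 h down to 49%. Of the reactions considered, X + L → Z is the one that lowers L, so I expect X to remain.

common to all: J 0.050 M

| flask | G | temperature | remark | time |
|---|---|---|---|---|
| Wednesday's | 1.2 equiv | 50 °C | the very flask that is asked about, followed so far |  |
| Friday's | 1.2 equiv | 35 °C | run made earlier |  |
| flask | 1.20 equiv | 50 °C |  | 15 h |

| run | time / h | L / % | J / % |
|---|---|---|---|
| Wednesday's | 1.33 | 43 | 1 |
| Wednesday's | 2.50 | 55 | 0 |
| Wednesday's | 4.00 | 56 | 0 |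
| Wednesday's | 8.00 | 54 | 0 |
| Wednesday's | 15.0 | 49 | 0 |
| Friday's | 3.00 | 45 | 0 |
| Friday's | 5.00 | 58 | 1 |
| Friday's | 8.00 | 63 | 0 |
| Friday's | 15.0 | 64 | 0 |
| Friday's | 30.0 | 64 | 2 |

(scatter of a reading: 1.5 percentage points)

- north: change nothing and wait 5.0 h more
- north-west: at 15 h add G, 100% of the amount charged, then wait 5.0 h
- south-east: at 15 h raise the temperature by 20 K, then wait 5.0 h

- a species is counted by the J in it: one Z counts as two
- amounts and yields of L count Q too
- given per volume of solution although it is solid: J, Q
- additions leave the volume as it is
- reactions considered so far: J <-> X; X + G -> L; X + L -> Z; 2 G -> E; Q <-> L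
- at the start none of J is in solution

1. L, in percent of the J first charged, at 15 h
2. the remedy with the largest gain of L, or "none" below 2 percentage points (north / north-west / south-east / none)
3. L present, in percent of the J first charged, after north
4. L present, in percent of the J first charged, after south-east

I assume that from the peak on no G reaches X, G being the limiting reagent. Each turn then removes one L and one X, so L minus X stays constant and L can sink as far as that difference. With Z counted as two, L, X and Z add up to the charge, so at the peak the difference is 12.0% plus whatever Z exists by then.

Taking that Z as nothing, I put X at 44.0% at the peak. I also assume Q holds dissolved L steady, which makes the loss pseudo-first-order in X. The fall of L then gives X a lifetime of 63.6 h. Over about 3.33 h before the peak, that lifetime makes 4.61% of Z. I put this back in: the lifetime shortens to 56.4 h, Z stays near 4.66%, and the difference becomes 16.7%.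

The weak link is this early Z, which borrows a late pace. So I reforge it from Friday's run, where L reads 64% at 30.0 h; the remaining 36.0% stands in X and Z together, and I count it all as Z to get an upper end. That ratio of Z to L, applied at Wednesday's peak, gives 31.5% of Z and a difference of 43.5%, too high if any of Friday's remainder is X. I commit to the mean, 30.1%, as the floor, L minus the X beside it once no G reaches X.

Against the reading of 49%, that leaves 18.9% of X. Waiting at the same pace gives 45.8%. I expect north-west to gain somewhat less than that X, and south-east to leave L above the floor.

The forecast gives 49% now, 47% after north, 45% after south-east, and chooses north-west. It speaks of “the X pool, which I guess at about 5%”, where mine is 18.9%.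

The flask gives 48.8% now, 45.9% after north and 39.0% after south-east, and the best remedy is north-west, with a gain of 16 percentage points.

    J ⇌ X, rate k1*(cs1 - [X]) while solid is left; crystals form when [X] > cs1 (solubility = 35.0 mM, k = 8.06 × 10⁻⁴ s⁻¹)
    X + G → L (k = 0.0107 M⁻¹ s⁻¹, Ea = 68.0 kJ mol⁻¹)
    X + L → Z (k = 0.00658 M⁻¹ s⁻¹, Ea = 71.0 kJ mol⁻¹)
    2 G → E (k = 0.00285 M⁻¹ s⁻¹, Ea = 67.0 kJ mol⁻¹)
    Q ⇌ L, rate k5*(cs5 - [L]) while solid is left; crystals form when [L] > cs5 (solubility = 1.60 mM, k = 0.00321 s⁻¹)
    (constants at 50 °C)

At 15.0 h, G stands at 0.020% of its charge, L at 48.8% and X at 17.4%. Their difference is 31.4%, above my floor of 30.1%, and L reads 31.6% at 150 h. So X was more than the forecast's 5, and south-east took L down to 39.0%. The neighbouring flask with 0.085 M of J ends with G at 0%, L at 29.6% and X at 28.9%. Its floor is 0.700% of the J charged, with 41.5% already in Z.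

(Readings and results come from a simulation with made-up constants, and the scatter is random.)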